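At late times each flask holds what its coupling partner has already made, so I began from how that partner divides between substrate and target.

    substrate + coupling partner → target (k1 = 0.0169 M⁻¹ min⁻¹)
    coupling partner + target → over-reaction product (k2 = 0.0219 M⁻¹ min⁻¹)
    2 coupling partner → self-condensation product (k3 = 0.0274 M⁻¹ min⁻¹)
    2 substrate → homo dimer (k4 = 4.66 × 10⁻⁵ M⁻¹ min⁻¹)

all flasks: time 20 h

|  | substrate | coupling partner | remark |
|---|---|---|---|
| blue | 0.20 M | 0.260 M | everything together at the start |
| violet | 0.20 M | 0.260 M (fed, over 12 h) | all else is in the flask from the start; the feed brings no volume worth counting |
| ochre | 0.20 M (fed, over 12 h) | 0.260 M | all else is in the flask from the start; the feed brings no volume worth counting |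
| green | 0.20 M | 0.260 M (fed, over 3.0 h) | all else is in the flask from the start; the feed brings no volume worth counting |

1. the best flask by share of target in target plus over-reaction product; "all alike" if 1.5 percentage points covers them all (blue / violet / ochre / green / all alike)
2. share of target in target plus over-reaction product at the end, blue
3. share of target in target plus over-reaction product at the end, violet
4. share of target in target plus over-reaction product at the end, ochre
5. share of target in target plus over-reaction product at the end, green

- percent here means substrate units held: one homo dimer counts as two
- a doubled species enters its step squared and goes two at a time
- run time (blue): 20 h

Coupling and over-reaction are each first order in [coupling partner], so that concentration cancels from the ratio of their rates. With the partner as charged in blue, substrate has a half-life of 2.6 h by coupling alone, and target has 2.0 h by over-reaction alone, the shorter of the two. Their ratio, 1.30, stays the same at any [coupling partner]. I carried it as s, the selectivity factor: the rate constant of over-reaction over that of coupling.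

I set the homo dimer aside because its rate constant is far smaller than that of coupling. With x as the fraction of substrate left, dividing the two rate laws gave target as (x − x^s)/(s − 1) of the charge. The share of target is then (x − x^s)/((s − 1)(1 − x)). This needs the whole substrate charge present from the start, so it covers blue, violet and green, however the partner arrives. At x = 0.5 it gave 62.7%. Ochre's substrate arrives by feed over 12 h, so the curve does not apply there. I stopped at this point, because I did not reckon how far x falls in each flask.

The forecast named ochre best, with 71.3% for blue, 60.5% for violet, 81.8% for ochre and 67% for green; it took ochre's figure from a stepwise estimate, on the ground that “partner meets little substrate and mostly self-condenses”.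

The simulation gave ochre as best at 81.4%, with blue at 71.4%, violet at 60.7% and green at 67.1%. Ochre ended with 81.4% of its substrate unreacted and 14.4% as target. Blue's 59.5% of substrate left, put into the curve with s, gives 70.7%. Green's 54.4% left gives 66.4%, and green ended at 67.1%.

Its constants are assumed; the result is computed.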